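## Structural features

The target is a carvone-type monoterpenoid: a cyclohexanone fused to an oxirane (7-oxabicyclo[4.1.0]heptan-2-one) and esterified at the α′-oxygen by a ten-carbon diester chain. The ring is numbered here C1 (ketone), C2 (methyl-bearing oxirane carbon), C3 (oxirane CH), C4 (CH2), C5 (isopropenyl) and C6 (acyloxy). The four stereocentres form two adjacent pairs, C5/C6 and C2/C3, joined through C1 on one side and C4 on the other. The C6 oxygen is trans to isopropenyl and cis to the oxirane oxygen; the absolute configuration is 2S,3S,5R,6R in this numbering, (1S,3R,4R,6S) in the bicyclic name. The chain is an (E)-4-oxy-2-methylbut-2-enoate whose allylic oxygen carries a tiglate, so it holds two conjugated E-enoates and one allylic ester. Fragile points are the α,β-epoxy ketone, the α-acyloxy ketone (acidic, epimerisable C6–H; ester prone to cleavage or migration), the allylic ester and the isopropenyl group. The real difficulty is the oxygen pattern: C6, C1, C2 and C3 are all oxygenated, at different oxidation and protection levels, with defined relative and absolute configuration, and the C1 and C6 oxygens must be told apart. The key step exploits the fact that C1 and C6 carry vicinal oxygens and lie between C2 (methyl) and C5 (three-carbon group), which are para to each other. This is the pattern of the cis-dihydrodiol of a para-disubstituted benzene, so all six ring carbons, both substituents and both oxygens can come from 4'-methylacetophenone.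

## Logic of the disconnections

17 ⇒ 16. The C1 carbonyl is taken back to a C1 carbinol. With C1 at the alcohol level, C6–H is not acidic, the oxirane is not yet part of an epoxy ketone, and O1 can still direct. The gain is that the most fragile array exists only in the last flask. The demand is a neutral oxidation that spares oxirane, esters and alkenes.

16 ⇒ 11 + 15. The acyl–O6 bond is cut. It is the only bond joining the oxygenated ring to the diester chain, so the synthesis becomes convergent. The demand is acylation at O6 and not at O1 of a cis-diol.

15 ⇒ 14 ⇒ 12 + 13. First the tert-butyl–O bond, then the C2=C3 double bond of the inner enoate, are cut. Both halves are purchasable esters, and the tert-butyl ester is orthogonal to the allylic ester. The demand is an E-selective cross-metathesis of the 1,1-disubstituted alkene of 13, and an acidolysis that does not ionise the allylic ester.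

11 ⇒ 10. The C2–O and C3–O bonds of the oxirane are cut. The allylic O1–H can deliver oxygen to its own face, which is also the face away from the C5 substituent. Two stereocentres are removed. The demand is chemoselectivity for C2=C3 over the 1,1-disubstituted alkene on C5.

10 ⇒ 9. The two O–H bonds are replaced by the C–O bonds of an isopropylidene acetal, because the diol must survive hydride and ylide reagents. The demand is a hydrolysis mild enough for an allylic alcohol and an isopropenyl group.

9 ⇒ 6 + 7. The exocyclic C=CH2 bond is cut back to C=O. The acetyl group is what the arene carries, what activates C4=C5 for conjugate reduction and what makes C5 epimerisable. One carbon then comes from 7. The demand is methylenation of an α-branched β-alkoxy methyl ketone without elimination.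

6 ⇒ 3. The C4–H and C5–H bonds are removed and C4=C5 is restored. The C5 stereocentre then becomes a matter of thermodynamics, and one stereocentre disappears. The demand is 1,4-delivery of hydride (not 1,6 or 1,2), followed by equilibration to the trans isomer without loss of O6.

3 ⇒ 2. The two acetal C–O bonds are cut. The demand is protection fast enough to outrun acid-induced aromatisation.

2 ⇒ 1. The C1–O and C6–O bonds are cut and the aromatic ring is restored. Vicinal cis oxygens flanked by para-related substituted carbons are the signature of enzymatic arene dihydroxylation. Every ring atom, both substituents and both oxygens then come from one achiral commercial arene, and all later stereocentres follow from C1/C6. The demand is an oxygenase that accepts 1 and chooses the enantiotopic face that treats acetyl as the large group.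

## Other disconnections considered

Alternative 1: The C2–C3 bond and the C2–O bond of the oxirane are cut together, which opens the carbocycle to the acyclic α-bromo ketone aldehyde A1 (C3 as aldehyde, C2 as the CHBr carbon, O6 as silyl ether). Forward, soft enolisation toward C2 would be followed by aldol addition to the aldehyde (six-membered ring closed through the enolate carbon) and 3-exo-tet displacement of bromide by the new alkoxide, giving silyl ether A2 in one operation. Desilylation and esterification with 15 would finish 17.
- In its favour: ring, quaternary C2 and oxirane arise together. C1 is a ketone and O6 is protected from the start, so the C1/C6 differentiation that burdens the chosen plan at step 9 does not arise; on this point Alternative 1 is the better design.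
- Against it: A1 must be made enantiopure with the correct C5/C6 relation by separate asymmetric chemistry before any ring exists. Enolisation must favour C2 over C6, and the enolisable aldehyde must not self-condense. The oxirane face relative to C5/C6 would be decided in the aldol step without a directing element, and only bromohydrins with anti-periplanar O and Br can close.
- Comparison: both plans use substrate control for C2/C3, but the chosen plan fixes that face twice (hydroxyl delivery, and anti to isopropenyl). The end games are equal in length (two steps from A2, two from 11). The front end of Alternative 1 is expected to be longer, since the chosen plan obtains ring, both oxygens and absolute configuration in step 1.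

Alternative 2: The C4–C5 and C1–C6 bonds are cut in a retro-Diels–Alder sense to isoprene A3 and the (E)-β-acyloxy enone A4, which already carries the whole diester chain. Forward, a chiral oxazaborolidinium-type Lewis acid would activate the ketone of A4, and the diene would add with para orientation to give adduct A5; the trans C5/C6 relation follows from the E alkene.
- In its favour: it is the most convergent plan, with skeleton, side chain and two stereocentres from one catalytic step. On convergence, on operations up to the ring, and on predictability of regio- and stereochemistry (a cycloaddition against an enzyme of unproven scope for 1) it is better than the chosen plan.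
- Against it: A5 has a methylene at C1. The ketone oxygen would need a late allylic oxidation in competition with C4, the C2 methyl, the isopropenyl group and the allylic positions of the chain. The acetyl group would have to be methylenated next to a β-acyloxy group, a far better leaving group than the acetal oxygen of 6. The oxirane could only come from nucleophilic epoxidation with three base-labile esters present.
- Comparison: the chosen plan delivers both ring oxygens at the right carbons in its key step, whereas Alternative 2 delivers only O6. Total step count would be similar or slightly lower for Alternative 2, but with weaker late steps.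

Alternative 3: The C5–C6 bond is cut, and the ring opens to the epoxy α-keto aldehyde A6, with the oxirane in place and C5 as the inner carbon of a trisubstituted alkene. Forward, an intramolecular carbonyl-ene reaction would join C6 to C5 with transfer of an allylic methyl hydrogen to oxygen, through a chair-like transition state. This closes the six-membered ring and forms the isopropenyl group and the C6 hydroxyl of A7; esterification with 15 would give 17.
- In its favour: the same type of cyclisation closes open-chain terpene aldehydes to trans-2-isopropenylcyclohexanols. C1 is already a ketone and A7 has a single hydroxyl, so acylation is unambiguous and no oxidation follows; in end-game economy and C1/C6 differentiation it is better than the chosen plan. The absolute configuration would come from an asymmetric epoxidation, equal or better in predictability than the enzymatic step.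
- Against it: A6 is a 1,2-dicarbonyl compound next to a quaternary oxirane, prone to hydration, oligomerisation and Lewis-acid-induced epoxide opening, and its preparation needs several oxidation-state adjustments. The induction from the C2/C3 oxirane to the new C5/C6 pair rests on a tether conformation with no directing group, whereas the chosen plan forms the oxirane last under double control. Prins-type pathways could compete.
- Comparison: Alternative 3 makes one ring bond and two stereocentres in its key step; the chosen plan makes two C–O bonds and two stereocentres on a preformed ring. Each carries one unproven selectivity, and overall length is likely comparable.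

Key step: step 1

Remarks on the chemistry:
- In 1 the two carbons that receive oxygen differ in kind: C6 is ortho to acetyl and meta to methyl, C1 is ortho to methyl and meta to acetyl. No adjacent pair is ortho to acetyl at both carbons; the only adjacent unsubstituted pairs are this one and its symmetry-equivalent partner.
- Assumption: toluene dioxygenase accepts 1 and places acetyl where the larger substituent binds, giving (1S,2R)-2; this extrapolates from acetophenone and 4-halotoluenes.
- Allyl tiglate 12 is taken as a purchased flavour-grade ester.

## Route

Step 1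
Reactants: 1 4'-methylacetophenone
Product: 2 (1S,2R)-3-acetyl-6-methylcyclohexa-3,5-diene-1,2-diol
Conditions: recombinant E. coli whole cells expressing toluene dioxygenase (todC1C2BA), glucose, air, phosphate buffer pH 7.4, 30 °C; EtOAc extraction at pH ≥ 7
Reagents that add atoms: dioxygen, O=O
Why: The non-haem iron oxygenase binds O2 at its mononuclear iron centre, receives two electrons from NADH through reductase and ferredoxin, and transfers both atoms of one O2 to the same face of two neighbouring unsubstituted ring carbons, so the C1–O and C6–O bonds form cis and the arene is left as the C2=C3–C4=C5 diene conjugated with acetyl. The closest known reaction type is the toluene dioxygenase cis-dihydroxylation of acetophenone and of para-substituted toluenes such as 4-iodotoluene. No ring is closed. Both new stereocentres (C1 S, C6 R) are set by the enzyme: the cis relation follows from the mechanism, and the absolute sense from the orientation of the arene in the active site, where acetyl is expected to take the place of the methyl group of toluene. Regioselectivity needs no control, because the two pairs of adjacent unsubstituted carbons of a para-disubstituted benzene are symmetry-equivalent and only the enantiotopic choice remains. The step needs enantioselectivity and chemoselectivity over benzylic hydroxylation and carbonyl reduction; a host without diol dehydrogenase lets 2 accumulate, and work-up at pH ≥ 7 prevents dehydration to a phenol.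

Step 2
Reactants: 2 (1S,2R)-3-acetyl-6-methylcyclohexa-3,5-diene-1,2-diol
Product: 3 1-[(3aR,7aS)-2,2,7-trimethyl-3a,7a-dihydro-1,3-benzodioxol-4-yl]ethan-1-one
Conditions: Me2C(OMe)2, p-TsOH·H2O (cat.), acetone, 0 °C → rt; Et3N quench
Reagents that add atoms: 2,2-dimethoxypropane, COC(C)(C)OC
Why: Acid-catalysed transketalisation of a cis-1,2-diol (acetonide formation) is fast and standard for arene cis-dihydrodiols; short exposure and the amine quench limit aromatisation. The cis-fused dioxolane masks both hydroxyls for the hydride and ylide steps.

Step 3
Reactants: 3 1-[(3aR,7aS)-2,2,7-trimethyl-3a,7a-dihydro-1,3-benzodioxol-4-yl]ethan-1-one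
Product: 6 1-[(3aR,4S,7aS)-2,2,7-trimethyl-3a,4,5,7a-tetrahydro-1,3-benzodioxol-4-yl]ethan-1-one (acetyl trans to O6), via dimethylphenylsilyl enol ether 4 (not isolated), via kinetic C5-epimeric ketone 5 (not isolated)
Conditions: [(Ph3P)CuH]6 (5 mol%), PhMe2SiH (1.3 equiv), toluene, rt; then K2CO3 (0.5 equiv), MeOH, 0 °C → rt
Reagents that add atoms: none
Why: Copper hydride conjugate reduction (catalytic 1,4-hydrosilylation of an enone) should deliver hydride to the unsubstituted β-carbon C4 rather than the methyl-bearing δ-carbon C2, giving silyl enol ether 4 and leaving C2=C3 isolated. Methanolysis releases the ketone as kinetic mixture 5, and carbonate in methanol equilibrates C5 through the enolate to the isomer with acetyl on the convex face, trans to O6. C5 is thus set under thermodynamic control by the enzyme-derived centres; mild base and low temperature are chosen to keep β-elimination of O6 slow.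

Step 4
Reactants: 6 1-[(3aR,4S,7aS)-2,2,7-trimethyl-3a,4,5,7a-tetrahydro-1,3-benzodioxol-4-yl]ethan-1-one, 7 methyltriphenylphosphonium bromide
Product: 9 (3aR,4R,7aS)-2,2,7-trimethyl-4-(prop-1-en-2-yl)-3a,4,5,7a-tetrahydro-1,3-benzodioxole, via methylenetriphenylphosphorane 8 (not isolated)
Conditions: 7 (1.5 equiv), KOtBu (1.4 equiv), THF, 0 °C; then 6, 0 °C → rt
Reagents that add atoms: none
Why: Wittig methylenation of a methyl ketone; a slight excess of phosphonium salt over base keeps free alkoxide out of the flask. Any epimerisation at C5 only returns the more stable trans isomer already in hand, and no stereocentre is formed.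

Step 5
Reactants: 9 (3aR,4R,7aS)-2,2,7-trimethyl-4-(prop-1-en-2-yl)-3a,4,5,7a-tetrahydro-1,3-benzodioxole
Product: 10 (1R,2S,6R)-3-methyl-6-(prop-1-en-2-yl)cyclohex-3-ene-1,2-diol
Conditions: AcOH–H2O (4:1), 45 °C
Reagents that add atoms: none
Why: Mild aqueous acid hydrolysis of the isopropylidene acetal; acetic acid is too weak to hydrate the isopropenyl group or ionise the allylic C1–O bond.

Step 6
Reactants: 10 (1R,2S,6R)-3-methyl-6-(prop-1-en-2-yl)cyclohex-3-ene-1,2-diol
Product: 11 (1R,2R,3R,4R,6S)-1-methyl-4-(prop-1-en-2-yl)-7-oxabicyclo[4.1.0]heptane-2,3-diol
Conditions: VO(acac)2 (3 mol%), t-BuOOH (1.3 equiv, in decane), CH2Cl2, 0 °C → rt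
Reagents that add atoms: tert-butyl hydroperoxide, CC(C)(C)OO
Why: Vanadium-catalysed hydroxyl-directed epoxidation of a trisubstituted allylic alcohol: the C1 alkoxide, pseudoaxial because of A(1,2) strain with the C2 methyl, binds vanadium and delivers oxygen to its own face. That face is also the one away from the C5 isopropenyl group, so C2 (R) and C3 (S) are set by C1 with both effects matched. The isopropenyl alkene is only homoallylic to a hydroxyl and should react far more slowly.

Step 7
Reactants: 12 allyl tiglate [prop-2-en-1-yl (2E)-2-methylbut-2-enoate], 13 tert-butyl methacrylate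
Product: 14 tert-butyl (2E)-2-methyl-4-{[(2E)-2-methylbut-2-enoyl]oxy}but-2-enoate
Conditions: second-generation Hoveyda–Grubbs catalyst (5 mol%), 13 (4 equiv), CH2Cl2, 40 °C
Reagents that add atoms: none
Why: Olefin cross-metathesis of a terminal alkene with a 1,1-disubstituted acrylate-type partner that does not homodimerise; loss of ethene drives the reaction and the trisubstituted enoate should form as the more stable E isomer. The trisubstituted tiglate alkene of 12 is inert to the catalyst.

Step 8
Reactants: 14 tert-butyl (2E)-2-methyl-4-{[(2E)-2-methylbut-2-enoyl]oxy}but-2-enoate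
Product: 15 (2E)-2-methyl-4-{[(2E)-2-methylbut-2-enoyl]oxy}but-2-enoic acid
Conditions: CF3CO2H–CH2Cl2 (1:4), 0 °C → rt
Reagents that add atoms: none
Why: Acidolysis of a tert-butyl ester through the tert-butyl cation. The primary allylic ester is not ionised, because its allyl system is conjugated with an ester, and both enoates tolerate trifluoroacetic acid.

Step 9
Reactants: 11 (1R,2R,3R,4R,6S)-1-methyl-4-(prop-1-en-2-yl)-7-oxabicyclo[4.1.0]heptane-2,3-diol, 15 (2E)-2-methyl-4-{[(2E)-2-methylbut-2-enoyl]oxy}but-2-enoic acid
Product: 16 (1R,2R,3R,4R,6S)-2-hydroxy-1-methyl-4-(prop-1-en-2-yl)-7-oxabicyclo[4.1.0]heptan-3-yl (2E)-2-methyl-4-{[(2E)-2-methylbut-2-enoyl]oxy}but-2-enoate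
Conditions: 15 (1.05 equiv), EDC·HCl [N-(3-dimethylaminopropyl)-N′-ethylcarbodiimide hydrochloride] (1.2 equiv), DMAP (0.1 equiv), CH2Cl2, −20 → 0 °C
Reagents that add atoms: none
Why: Steglich esterification with limiting acid: in the preferred half-chair the C6 hydroxyl is equatorial next to an equatorial isopropenyl group, while the C1 hydroxyl is pseudoaxial, flanked by the fully substituted oxirane carbon C2 and hydrogen-bonded to the oxirane oxygen. Acylation should therefore go mainly to O6, and acyl migration, if any, would also favour the equatorial C6 ester. No stereocentre changes, and the carbodiimide conditions avoid deconjugation of the enoate.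

Step 10
Reactants: 16 (1R,2R,3R,4R,6S)-2-hydroxy-1-methyl-4-(prop-1-en-2-yl)-7-oxabicyclo[4.1.0]heptan-3-yl (2E)-2-methyl-4-{[(2E)-2-methylbut-2-enoyl]oxy}but-2-enoate
Product: 17 (1S,3R,4R,6S)-1-methyl-2-oxo-4-(prop-1-en-2-yl)-7-oxabicyclo[4.1.0]heptan-3-yl (2E)-2-methyl-4-{[(2E)-2-methylbut-2-enoyl]oxy}but-2-enoate (target)
Conditions: Dess–Martin periodinane (1.3 equiv), NaHCO3, CH2Cl2, 0 °C → rt
Reagents that add atoms: none
Why: Dess–Martin oxidation of the secondary C1 alcohol under buffered, non-basic conditions should give the epoxy ketone without epimerising the now acidic C6–H or opening the oxirane. Alkenes and esters are inert to the reagent.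

## Compound list

1 | 4'-methylacetophenone | CC(=O)c1ccc(C)cc1 | starting material
2 | (1S,2R)-3-acetyl-6-methylcyclohexa-3,5-diene-1,2-diol | CC(=O)C1=CC=C(C)[C@H](O)[C@@H]1O | intermediate
3 | 1-[(3aR,7aS)-2,2,7-trimethyl-3a,7a-dihydro-1,3-benzodioxol-4-yl]ethan-1-one | CC(=O)C1=CC=C(C)[C@@H]2OC(C)(C)O[C@H]12 | intermediate
4 | dimethylphenylsilyl enol ether of 6 (enol geometry not defined), not isolated | CC(O[Si](C)(C)c3ccccc3)=C1CC=C(C)[C@@H]2OC(C)(C)O[C@H]12 | intermediate
5 | kinetic ketone mixture, drawn as the cis epimer 1-[(3aR,4R,7aS)-2,2,7-trimethyl-3a,4,5,7a-tetrahydro-1,3-benzodioxol-4-yl]ethan-1-one, not isolated | CC(=O)[C@@H]1CC=C(C)[C@@H]2OC(C)(C)O[C@H]12 | intermediate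
6 | 1-[(3aR,4S,7aS)-2,2,7-trimethyl-3a,4,5,7a-tetrahydro-1,3-benzodioxol-4-yl]ethan-1-one | CC(=O)[C@H]1CC=C(C)[C@@H]2OC(C)(C)O[C@H]12 | intermediate
7 | methyltriphenylphosphonium bromide | C[P+](c1ccccc1)(c1ccccc1)c1ccccc1.[Br-] | starting material
8 | methylenetriphenylphosphorane, not isolated | C=P(c1ccccc1)(c1ccccc1)c1ccccc1 | intermediate
9 | (3aR,4R,7aS)-2,2,7-trimethyl-4-(prop-1-en-2-yl)-3a,4,5,7a-tetrahydro-1,3-benzodioxole | C=C(C)[C@H]1CC=C(C)[C@@H]2OC(C)(C)O[C@H]12 | intermediate
10 | (1R,2S,6R)-3-methyl-6-(prop-1-en-2-yl)cyclohex-3-ene-1,2-diol | C=C(C)[C@H]1CC=C(C)[C@H](O)[C@@H]1O | intermediate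
11 | (1R,2R,3R,4R,6S)-1-methyl-4-(prop-1-en-2-yl)-7-oxabicyclo[4.1.0]heptane-2,3-diol | C=C(C)[C@H]1C[C@@H]2O[C@]2(C)[C@H](O)[C@@H]1O | intermediate
12 | allyl tiglate, prop-2-en-1-yl (2E)-2-methylbut-2-enoate | C=CCOC(=O)/C(C)=C/C | starting material
13 | tert-butyl methacrylate | C=C(C)C(=O)OC(C)(C)C | starting material
14 | tert-butyl (2E)-2-methyl-4-{[(2E)-2-methylbut-2-enoyl]oxy}but-2-enoate | CC(C)(C)OC(=O)/C(C)=C/COC(=O)/C(C)=C/C | intermediate
15 | (2E)-2-methyl-4-{[(2E)-2-methylbut-2-enoyl]oxy}but-2-enoic acid | OC(=O)/C(C)=C/COC(=O)/C(C)=C/C | intermediate
16 | (1R,2R,3R,4R,6S)-2-hydroxy-1-methyl-4-(prop-1-en-2-yl)-7-oxabicyclo[4.1.0]heptan-3-yl (2E)-2-methyl-4-{[(2E)-2-methylbut-2-enoyl]oxy}but-2-enoate | C=C(C)[C@H]1C[C@@H]2O[C@]2(C)[C@H](O)[C@@H]1OC(=O)/C(C)=C/COC(=O)/C(C)=C/C | intermediate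
17 | (1S,3R,4R,6S)-1-methyl-2-oxo-4-(prop-1-en-2-yl)-7-oxabicyclo[4.1.0]heptan-3-yl (2E)-2-methyl-4-{[(2E)-2-methylbut-2-enoyl]oxy}but-2-enoate | C=C(C)[C@H]1C[C@@H]2O[C@]2(C)C(=O)[C@@H]1OC(=O)/C(C)=C/COC(=O)/C(C)=C/C | target

## Step count and least certain steps

Total step count: 10. Longest linear sequence: 8 steps (steps 1–6, 9 and 10, from 1); steps 7 and 8 form the two-step side branch.

Step 1 (key step). Most likely to go wrong: poor binding or turnover, because both ring positions flanking the oxidised bond are substituted and one substituent is a ketone. Benzylic hydroxylation of the methyl group or carbonyl reduction by host enzymes could compete, and enantiomeric purity would suffer if the arene binds in both orientations. Fallback (iodine as the directing substituent, acetyl introduced afterwards by coupling): it sets out at the stage of 1, with commercial 4-iodotoluene fed to the same cells in its place, and returns at 3. The cells should give (1S,2S)-3-iodo-6-methylcyclohexa-3,5-diene-1,2-diol F1. Acetonide formation as in step 2 would give (3aS,7aS)-4-iodo-2,2,7-trimethyl-3a,7a-dihydro-1,3-benzodioxole F2. Stille coupling with tributyl(1-ethoxyvinyl)stannane (Pd(PPh3)4, CuI, DMF, rt) would give (3aR,7aS)-4-(1-ethoxyethenyl)-2,2,7-trimethyl-3a,7a-dihydro-1,3-benzodioxole F3, and brief treatment with dilute HCl in THF at 0 °C would hydrolyse the enol ether to 3.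

Step 3. Most likely to go wrong: hydride delivery to the δ-carbon (1,6) or to the carbonyl instead of C4; E1cB expulsion of the acetal oxygen O6 from the enolate during equilibration, since the ketone is β-alkoxy-substituted; or a thermodynamic preference for the trans isomer that is too small. Fallback (kinetic, hydroxyl-directed hydrogen delivery instead of thermodynamic protonation): it sets out from 2 and returns at 11. Directed epoxidation of 2 (VO(acac)2, t-BuOOH, CH2Cl2) at the more electron-rich C2=C3 bond, syn to O1, would give 1-[(1R,2R,3R,6S)-2,3-dihydroxy-1-methyl-7-oxabicyclo[4.1.0]hept-4-en-4-yl]ethan-1-one F4. Hydrogenation with [Ir(cod)(PCy3)(py)]PF6 and H2 in CH2Cl2, directed by the C6 hydroxyl, would add hydrogen to C4=C5 from the oxygenated face and give 1-[(1R,2R,3R,4S,6S)-2,3-dihydroxy-1-methyl-7-oxabicyclo[4.1.0]heptan-4-yl]ethan-1-one F5, with acetyl trans to O6. Methylenation with excess Ph3P=CH2 (or Cp2TiMe2) would give 11.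

Step 9. Most likely to go wrong: insufficient discrimination between the two secondary hydroxyls, with acylation at O1, bis-acylation or acyl migration between the cis oxygens. Fallback (tell the oxygens apart by oxidation state, not by acylation rate): it sets out from 10 and returns at 17. Allylic-selective oxidation of 10 with MnO2 in CH2Cl2 would give (5R,6R)-6-hydroxy-2-methyl-5-(prop-1-en-2-yl)cyclohex-2-en-1-one F6, which has a single hydroxyl. Steglich esterification with 15 would give (1R,6R)-3-methyl-2-oxo-6-(prop-1-en-2-yl)cyclohex-3-en-1-yl (2E)-2-methyl-4-{[(2E)-2-methylbut-2-enoyl]oxy}but-2-enoate F7. Nucleophilic epoxidation (t-BuOOH, DBU, CH2Cl2, 0 °C), anti to the isopropenyl group as in carvone, would give 17; the price is a basic last step on an ester-rich substrate.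

Step 7. Most likely to go wrong: slow turnover with the 1,1-disubstituted acrylate partner, so that homodimerisation of 12 and ruthenium hydride double-bond migration take over. Fallback (carbonyl olefination instead of metathesis): it sets out from 12 and returns at 14. Oxidative cleavage of the terminal alkene of 12 (OsO4 cat., NaIO4, 2,6-lutidine, dioxane–H2O) would give 2-oxoethyl (2E)-2-methylbut-2-enoate F8. Wittig reaction with the stabilised ylide tert-butyl 2-(triphenylphosphoranylidene)propanoate (CH2Cl2, rt) would give the E-enoate 14.

## Further compounds

F1 | step 1 | (1S,2S)-3-iodo-6-methylcyclohexa-3,5-diene-1,2-diol | IC1=CC=C(C)[C@H](O)[C@@H]1O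
F2 | step 1 | (3aS,7aS)-4-iodo-2,2,7-trimethyl-3a,7a-dihydro-1,3-benzodioxole | IC1=CC=C(C)[C@@H]2OC(C)(C)O[C@H]12
F3 | step 1 | (3aR,7aS)-4-(1-ethoxyethenyl)-2,2,7-trimethyl-3a,7a-dihydro-1,3-benzodioxole | CCOC(=C)C1=CC=C(C)[C@@H]2OC(C)(C)O[C@H]12
F4 | step 3 | 1-[(1R,2R,3R,6S)-2,3-dihydroxy-1-methyl-7-oxabicyclo[4.1.0]hept-4-en-4-yl]ethan-1-one | CC(=O)C1=C[C@@H]2O[C@]2(C)[C@H](O)[C@@H]1O
F5 | step 3 | 1-[(1R,2R,3R,4S,6S)-2,3-dihydroxy-1-methyl-7-oxabicyclo[4.1.0]heptan-4-yl]ethan-1-one | CC(=O)[C@H]1C[C@@H]2O[C@]2(C)[C@H](O)[C@@H]1O
F6 | step 9 | (5R,6R)-6-hydroxy-2-methyl-5-(prop-1-en-2-yl)cyclohex-2-en-1-one | C=C(C)[C@H]1CC=C(C)C(=O)[C@@H]1O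
F7 | step 9 | (1R,6R)-3-methyl-2-oxo-6-(prop-1-en-2-yl)cyclohex-3-en-1-yl (2E)-2-methyl-4-{[(2E)-2-methylbut-2-enoyl]oxy}but-2-enoate | C=C(C)[C@H]1CC=C(C)C(=O)[C@@H]1OC(=O)/C(C)=C/COC(=O)/C(C)=C/C
F8 | step 7 | 2-oxoethyl (2E)-2-methylbut-2-enoate | O=CCOC(=O)/C(C)=C/C
A1 | alternative 1 | (3R,4R)-6-bromo-4-[(tert-butyldimethylsilyl)oxy]-5-oxo-3-(prop-1-en-2-yl)heptanal (C6 epimers) | C=C(C)[C@@H](CC=O)[C@@H](O[Si](C)(C)C(C)(C)C)C(=O)C(C)Br
A2 | alternative 1 | (1S,3R,4R,6S)-3-[(tert-butyldimethylsilyl)oxy]-1-methyl-4-(prop-1-en-2-yl)-7-oxabicyclo[4.1.0]heptan-2-one | C=C(C)[C@H]1C[C@@H]2O[C@]2(C)C(=O)[C@@H]1O[Si](C)(C)C(C)(C)C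
A3 | alternative 2 | isoprene (2-methylbuta-1,3-diene) | C=CC(C)=C
A4 | alternative 2 | (1E)-3-oxobut-1-en-1-yl (2E)-2-methyl-4-{[(2E)-2-methylbut-2-enoyl]oxy}but-2-enoate | CC(=O)/C=C/OC(=O)/C(C)=C/COC(=O)/C(C)=C/C
A5 | alternative 2 | (1S,6S)-6-acetyl-3-methylcyclohex-3-en-1-yl (2E)-2-methyl-4-{[(2E)-2-methylbut-2-enoyl]oxy}but-2-enoate (trans) | CC(=O)[C@H]1CC=C(C)C[C@@H]1OC(=O)/C(C)=C/COC(=O)/C(C)=C/C
A6 | alternative 3 | 2-[(2S,3S)-2-methyl-3-(3-methylbut-2-en-1-yl)oxiran-2-yl]-2-oxoacetaldehyde | CC(C)=CC[C@@H]1O[C@]1(C)C(=O)C=O
A7 | alternative 3 | (1S,3R,4R,6S)-3-hydroxy-1-methyl-4-(prop-1-en-2-yl)-7-oxabicyclo[4.1.0]heptan-2-one | C=C(C)[C@H]1C[C@@H]2O[C@]2(C)C(=O)[C@@H]1O
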